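**Plan**

- Ring numbering used below: C1 = quaternary carbon (CH2OH and homofarnesyl chain), C2 = CH bearing the 3-hydroxypropyl group, C3 = ring carbon of the exocyclic enal, C4 and C5 = CH2, C6 = C(CH3)OH. The enabling feature is that oxygenated C6 lies 1,4 to trigonal C3 and C1 carries a one-carbon acceptor, so C5=C6(OSi)–C1(CO2Me)=C2 is a 2-silyloxydiene and C4=C3 a ketene equivalent.
- Retrosynthesis: enal ⇒ C3 ketone (through C3=CBr2, methyl first, formyl second); C6–CH3 ⇒ C6 ketone; C1–chain ⇒ β-keto ester alkylation; ring bonds C2–C3 and C4–C5 together ⇒ Diels–Alder reaction of the diene with a chiral 5-methylidene-1,3-dioxolan-4-one.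
- Forward: dienophile (3 steps) and diene (2 steps); the cycloaddition closes the only ring; the homofarnesyl chain (made separately in 4 steps) is joined at C1; methyl is added to C6; LiAlH4 then NaIO4 unmask C1–CH2OH and C3=O; the enal is built on C3; desilylation ends the route.
- Stereochemistry: the single bought stereocentre of (R)-lactic acid fixes the acetal carbon of the dienophile, which sets C2 in the cycloaddition (diene anti to tert-butyl, lactone carbonyl exo). C2 then directs C1 (alkylation trans to the C2 side chain) and C6 (methyl enters anti to the ester and the C2 side chain). The auxiliary carbons leave as neopentyl alcohol and formaldehyde.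
- Alkene geometry: the two C–Br bonds of C3=CBr2 differ sterically; palladium should insert cis to C4H2, so methyl ends cis to C4 and the formyl group cis to C2.

Key step: step 6

Remark on the chemistry: 4-[(tert-butyldimethylsilyl)oxy]butanal is taken as a purchasable aldehyde (otherwise two steps from butane-1,4-diol).

**Route**

Step 1
Reactants: 1 (R)-lactic acid; 2 pivalaldehyde (2,2-dimethylpropanal)
Product: 3 (2R,5R)-2-tert-butyl-5-methyl-1,3-dioxolan-4-one (tert-butyl cis to methyl)
Conditions: p-TsOH (cat.), H2SO4 (cat.), pentane, reflux, azeotropic removal of water; crystallisation of the cis isomer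
Reagents that add atoms: none
Why: Acid-catalysed acetalisation of an α-hydroxy acid under thermodynamic control should give the cis-dioxolanone, so the bought C5 stereocentre sets the acetal carbon C2, which survives when C5 later becomes trigonal.

Step 2
Reactants: 3 (2R,5R)-2-tert-butyl-5-methyl-1,3-dioxolan-4-one
Product: 4 (2S,5S)-5-bromo-2-tert-butyl-5-methyl-1,3-dioxolan-4-one (bromine trans to tert-butyl)
Conditions: N-bromosuccinimide, AIBN (cat.), PhCF3, reflux
Reagents that add atoms: N-bromosuccinimide, O=C1CCC(=O)N1Br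
Why: Wohl–Ziegler radical bromination should take place at the captodatively stabilised C5–H, the bromine entering trans to the tert-butyl group.

Step 3
Reactants: 4 (2S,5S)-5-bromo-2-tert-butyl-5-methyl-1,3-dioxolan-4-one
Product: 5 (2R)-2-tert-butyl-5-methylidene-1,3-dioxolan-4-one
Conditions: Et3N, CH2Cl2, 0 °C to rt
Reagents that add atoms: none
Why: E2 dehydrobromination of the tertiary α-bromo lactone should give the exocyclic α-alkoxyacrylate, a chiral ketene-equivalent dienophile whose only stereocentre is the acetal carbon.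

Step 4
Reactants: 6 4-[(tert-butyldimethylsilyl)oxy]butanal; 7 methyl acetoacetate
Product: 8 methyl (2Z)-2-acetyl-6-[(tert-butyldimethylsilyl)oxy]hex-2-enoate
Conditions: piperidine (cat.), AcOH (cat.), 4 Å molecular sieves, CH2Cl2, 0 °C to rt; chromatography, the E isomer being re-equilibrated under the same conditions
Reagents that add atoms: none
Why: Knoevenagel condensation should give the alkylidene β-keto ester, the Z isomer (side chain cis to the ester, trans to the acetyl group) being the one needed for an s-cis diene with an outward side chain.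

Step 5
Reactants: 8 methyl (2Z)-2-acetyl-6-[(tert-butyldimethylsilyl)oxy]hex-2-enoate
Product: 9 methyl (2Z)-6-[(tert-butyldimethylsilyl)oxy]-2-{1-[(triethylsilyl)oxy]ethenyl}hex-2-enoate
Conditions: Et3SiOTf, Et3N, CH2Cl2, −78 °C
Reagents that add atoms: triethylsilyl trifluoromethanesulfonate, CC[Si](CC)(CC)OS(=O)(=O)C(F)(F)F
Why: Soft enolisation of the methyl ketone (O-silylation, then kinetic loss of a proton from the adjacent CH3) should give the cross-conjugated 2-silyloxydiene, as with other α,β-unsaturated methyl ketones, without touching the C2=C3 geometry.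

Step 6
Reactants: 9 methyl (2Z)-6-[(tert-butyldimethylsilyl)oxy]-2-{1-[(triethylsilyl)oxy]ethenyl}hex-2-enoate; 5 (2R)-2-tert-butyl-5-methylidene-1,3-dioxolan-4-one
Product: 11 methyl (2R)-2-tert-butyl-6-{3-[(tert-butyldimethylsilyl)oxy]propyl}-4,8-dioxo-1,3-dioxaspiro[4.5]decane-7-carboxylate (side chain cis to the acetal ring oxygen on the spiro carbon; ester carbon unfixed, keto and enol forms), via triethylsilyl enol ether cycloadduct 10 (not isolated)
Conditions: toluene, BHT (cat.), 90 °C, sealed tube; then 0.5 M aq. HCl, THF, 0 °C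
Reagents that add atoms: none
Why: The step is a thermal, concerted but asynchronous Diels–Alder reaction of normal electron demand in which the nucleophilic CH2 terminus of the silyloxydiene (future C5) bonds to the CH2 of the α-alkoxyacrylate (future C4) and the ester-activated diene terminus (future C2) bonds to its oxygenated carbon (future C3). The closest known reaction type is the cycloaddition of 2-silyloxy-1,3-dienes, and of acyclic dienes in general, with 2-tert-butyl-5-methylidene-1,3-dioxolan-4-ones used as chiral ketene equivalents. One ring is closed, the six-membered carbocycle C1–C6, by suprafacial [4+2] cycloaddition that forms both ring bonds at once and leaves the dioxolanone as a spiro ring on C3. The new stereocentres C2 and C3 are controlled by the acetal carbon of 5: the diene should add to the face of the methylidene group opposite the tert-butyl group with the lactone carbonyl exo, which with the Z diene places the side chain cis to the acetal ring oxygen and gives C2 the configuration of the target. The step needs regio, facial and exo selectivity; the first is secured by the matched polarisation of the partners (silyloxy donor on C6, ester acceptor on C1, captodative dienophile), the second by the tert-butyl group, and the third by the exo preference of α-oxygenated methylidene lactones, reinforced by the C1 ester beneath the endo position. Dilute acid on work-up should hydrolyse only the triethylsilyl enol ether and deliver the β-keto ester, whose C1 is set in step 11.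

Step 7
Reactants: 12 (2E,6E)-farnesol
Product: 13 (2E,6E)-farnesal
Conditions: TEMPO (cat.), PhI(OAc)2, CH2Cl2, rt
Reagents that add atoms: none
Why: Nitroxyl-catalysed oxidation of the allylic alcohol should stop at the enal without isomerising the 2,3-double bond.

Step 8
Reactants: 13 (2E,6E)-farnesal
Product: 14 (3E,7E)-4,8,12-trimethyltrideca-1,3,7,11-tetraene
Conditions: Ph3PCH3Br, KOtBu, THF, 0 °C
Reagents that add atoms: methyltriphenylphosphonium bromide, C[P+](c1ccccc1)(c1ccccc1)c1ccccc1.[Br-]
Why: Wittig methylenation of the enal should give the terminal diene without touching the trisubstituted alkenes.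

Step 9
Reactants: 14 (3E,7E)-4,8,12-trimethyltrideca-1,3,7,11-tetraene
Product: 16 (3E,7E)-4,8,12-trimethyltrideca-3,7,11-trien-1-ol (homofarnesol), via B-alkyl-9-borabicyclo[3.3.1]nonane 15 (not isolated)
Conditions: 9-BBN, THF, 0 °C to rt; then NaOH, H2O2, 0 °C
Reagents that add atoms: hydrogen peroxide, OO
Why: Hydroboration–oxidation with a bulky dialkylborane should be selective for the monosubstituted terminal alkene and place oxygen on the terminal carbon.

Step 10
Reactants: 16 (3E,7E)-4,8,12-trimethyltrideca-3,7,11-trien-1-ol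
Product: 17 (3E,7E)-homofarnesyl iodide (13-iodo-2,6,10-trimethyltrideca-2,6,10-triene)
Conditions: PPh3, N-iodosuccinimide, CH2Cl2, 0 °C
Reagents that add atoms: N-iodosuccinimide, O=C1CCC(=O)N1I
Why: Appel-type iodination of the primary alcohol proceeds by SN2 displacement of the alkoxyphosphonium ion and should leave the alkenes untouched.

Step 11
Reactants: 11 the spiro β-keto ester of step 6; 17 (3E,7E)-homofarnesyl iodide
Product: 18 methyl (2R)-2-tert-butyl-6-{3-[(tert-butyldimethylsilyl)oxy]propyl}-4,8-dioxo-7-[(3E,7E)-4,8,12-trimethyltrideca-3,7,11-trien-1-yl]-1,3-dioxaspiro[4.5]decane-7-carboxylate (chain trans, ester cis to the C2 side chain)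
Conditions: NaH, THF/DMF, 0 °C to 40 °C
Reagents that add atoms: none
Why: C-alkylation of the β-keto ester enolate with a primary iodide builds quaternary C1, and the electrophile should enter from the ring face opposite both the C2 side chain and the acetal oxygen on C3, leaving the ester cis to the side chain.

Step 12
Reactants: 18 the C1-alkylated β-keto ester
Product: 19 the C6 tertiary alcohol (8-hydroxy-8-methyl analogue of 18; hydroxyl cis to the ester and to the C2 side chain, methyl cis to the homofarnesyl chain)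
Conditions: MeMgBr, THF, −78 °C to −40 °C
Reagents that add atoms: methylmagnesium bromide, C[Mg]Br
Why: Grignard 1,2-addition to the ketone should occur by axial attack on the chair with axial ester and equatorial chain, anti to the ester and the C2 side chain, while the hindered ester and lactone carbonyls react more slowly at low temperature.

Step 13
Reactants: 19 the C6 tertiary alcohol
Product: 20 1,3-bis(hydroxymethyl)-4-methyl-2-{3-[(tert-butyldimethylsilyl)oxy]propyl}-3-[(3E,7E)-4,8,12-trimethyltrideca-3,7,11-trien-1-yl]cyclohexane-1,4-diol (tetraol; ring stereocentres as in 19)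
Conditions: LiAlH4, THF, 0 °C to rt
Reagents that add atoms: none
Why: Hydride reduction should convert the methyl ester into the C1 hydroxymethyl group and open the dioxolanone to the C3 tertiary/primary 1,2-diol, the acetal carbon leaving as neopentyl alcohol, with no stereocentre touched.

Step 14
Reactants: 20 the tetraol
Product: 21 (2R,3R,4R)-4-hydroxy-3-(hydroxymethyl)-4-methyl-2-{3-[(tert-butyldimethylsilyl)oxy]propyl}-3-[(3E,7E)-4,8,12-trimethyltrideca-3,7,11-trien-1-yl]cyclohexan-1-one
Conditions: NaIO4, THF/pH 7 buffer, 0 °C to rt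
Reagents that add atoms: none
Why: Malaprade glycol cleavage should unmask the C3 ketone under neutral conditions, so the adjacent C2 stereocentre is not epimerised and the 1,3-diol and alkenes stay inert.

Step 15
Reactants: 21 the keto diol
Product: 22 the di-tert-butylsilylene acetal of 21 (C1–CH2O and C6–O joined through Si(t-Bu)2 in a cis-fused 1,3,2-dioxasilinane)
Conditions: t-Bu2Si(OTf)2, 2,6-lutidine, CH2Cl2, 0 °C
Reagents that add atoms: di-tert-butylsilyl bis(trifluoromethanesulfonate), CC(C)(C)[Si](OS(=O)(=O)C(F)(F)F)(OS(=O)(=O)C(F)(F)F)C(C)(C)C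
Why: Silylene formation is favoured for the cis-1,3-diol and should protect the primary and the tertiary hydroxyl in one step before the phosphine and organolithium chemistry.

Step 16
Reactants: 22 the silylene-protected ketone
Product: 23 the C3 dibromomethylidene compound (C3=CBr2)
Conditions: CBr4, PPh3, Zn, CH2Cl2, rt to 40 °C
Reagents that add atoms: carbon tetrabromide, BrC(Br)(Br)Br
Why: Ramirez dibromoolefination with the non-basic ylide Ph3P=CBr2 should convert the ketone into the 1,1-dibromoalkene without epimerising C2.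

Step 17
Reactants: 23 the C3 dibromomethylidene compound
Product: 24 the (Z)-1-bromoethylidene compound (methyl cis to C4H2, bromine cis to C2)
Conditions: MeZnCl, PdCl2[(2-Ph2PC6H4)2O] (cat.), THF, 0 °C to rt
Reagents that add atoms: methylzinc chloride, C[Zn]Cl
Why: In this Negishi mono-coupling of a 1,1-dibromoalkene, oxidative addition should take place at the less hindered C–Br bond, the one cis to unsubstituted C4H2 and trans to branched C2, and the alkene geometry is fixed here.

Step 18
Reactants: 24 the (Z)-1-bromoethylidene compound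
Product: 26 the bis-silyl-protected (Z)-enal (formyl cis to C2), via tetrasubstituted vinyllithium 25 (not isolated)
Conditions: t-BuLi, Et2O, −78 °C; then DMF, −78 °C to 0 °C; then H2O
Reagents that add atoms: N,N-dimethylformamide, CN(C)C=O
Why: Bromine–lithium exchange should give a configurationally stable vinyllithium that is formylated by DMF with retention, so the aldehyde ends cis to C2.

Step 19
Reactants: 26 the bis-silyl-protected (Z)-enal
Product: 27 (2Z)-2-[(2S,3R,4R)-4-hydroxy-3-(hydroxymethyl)-2-(3-hydroxypropyl)-4-methyl-3-[(3E,7E)-4,8,12-trimethyltrideca-3,7,11-trien-1-yl]cyclohexylidene]propanal (target)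
Conditions: HF·pyridine, pyridine, THF, 0 °C to rt
Reagents that add atoms: none
Why: Fluoride-driven desilylation should remove the primary silyl ether and the silylene together under conditions that the enal, the tertiary alcohol and the trisubstituted alkenes tolerate.

**Compound list**

1 | (R)-lactic acid | C[C@@H](O)C(=O)O | starting material
2 | pivalaldehyde (2,2-dimethylpropanal) | CC(C)(C)C=O | starting material
3 | (2R,5R)-2-tert-butyl-5-methyl-1,3-dioxolan-4-one | C[C@H]1O[C@@H](C(C)(C)C)OC1=O | intermediate
4 | (2S,5S)-5-bromo-2-tert-butyl-5-methyl-1,3-dioxolan-4-one | C[C@@]1(Br)O[C@@H](C(C)(C)C)OC1=O | intermediate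
5 | (2R)-2-tert-butyl-5-methylidene-1,3-dioxolan-4-one | C=C1O[C@@H](C(C)(C)C)OC1=O | intermediate
6 | 4-[(tert-butyldimethylsilyl)oxy]butanal | CC(C)(C)[Si](C)(C)OCCCC=O | starting material
7 | methyl acetoacetate | COC(=O)CC(C)=O | starting material
8 | methyl (2Z)-2-acetyl-6-[(tert-butyldimethylsilyl)oxy]hex-2-enoate | CC(=O)/C(=C/CCCO[Si](C)(C)C(C)(C)C)C(=O)OC | intermediate
9 | methyl (2Z)-6-[(tert-butyldimethylsilyl)oxy]-2-{1-[(triethylsilyl)oxy]ethenyl}hex-2-enoate | C=C(O[Si](CC)(CC)CC)/C(=C/CCCO[Si](C)(C)C(C)(C)C)C(=O)OC | intermediate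
10 | triethylsilyl enol ether cycloadduct (8-triethylsilyloxy-dec-7-ene form of 11) | COC(=O)C1=C(O[Si](CC)(CC)CC)CC[C@]2(O[C@@H](C(C)(C)C)OC2=O)[C@@H]1CCCO[Si](C)(C)C(C)(C)C | intermediate
11 | methyl (2R)-2-tert-butyl-6-{3-[(tert-butyldimethylsilyl)oxy]propyl}-4,8-dioxo-1,3-dioxaspiro[4.5]decane-7-carboxylate | COC(=O)C1C(=O)CC[C@]2(O[C@@H](C(C)(C)C)OC2=O)[C@@H]1CCCO[Si](C)(C)C(C)(C)C | intermediate
12 | (2E,6E)-farnesol | CC(C)=CCC/C(C)=C/CC/C(C)=C/CO | starting material
13 | (2E,6E)-farnesal | CC(C)=CCC/C(C)=C/CC/C(C)=C/C=O | intermediate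
14 | (3E,7E)-4,8,12-trimethyltrideca-1,3,7,11-tetraene | CC(C)=CCC/C(C)=C/CC/C(C)=C/C=C | intermediate
15 | B-[(3E,7E)-homofarnesyl]-9-borabicyclo[3.3.1]nonane | CC(C)=CCC/C(C)=C/CC/C(C)=C/CCB1C2CCCC1CCC2 | intermediate
16 | (3E,7E)-4,8,12-trimethyltrideca-3,7,11-trien-1-ol (homofarnesol) | CC(C)=CCC/C(C)=C/CC/C(C)=C/CCO | intermediate
17 | (3E,7E)-homofarnesyl iodide | CC(C)=CCC/C(C)=C/CC/C(C)=C/CCI | intermediate
18 | C1-alkylated spiro β-keto ester (chain trans to the C2 side chain) | CC(C)=CCC/C(C)=C/CC/C(C)=C/CC[C@]1(C(=O)OC)[C@@H](CCCO[Si](C)(C)C(C)(C)C)[C@@]2(O[C@@H](C(C)(C)C)OC2=O)CCC1=O | intermediate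
19 | C6 tertiary alcohol (hydroxyl cis to ester and C2 side chain) | CC(C)=CCC/C(C)=C/CC/C(C)=C/CC[C@]1(C(=O)OC)[C@@H](CCCO[Si](C)(C)C(C)(C)C)[C@@]2(O[C@@H](C(C)(C)C)OC2=O)CC[C@@]1(C)O | intermediate
20 | tetraol (C1–CH2OH, C3–OH and C3–CH2OH, C6–OH) | CC(C)=CCC/C(C)=C/CC/C(C)=C/CC[C@]1(CO)[C@@H](CCCO[Si](C)(C)C(C)(C)C)[C@@](CO)(O)CC[C@@]1(C)O | intermediate
21 | (2R,3R,4R)-4-hydroxy-3-(hydroxymethyl)-4-methyl-2-{3-[(tert-butyldimethylsilyl)oxy]propyl}-3-[(3E,7E)-4,8,12-trimethyltrideca-3,7,11-trien-1-yl]cyclohexan-1-one | CC(C)=CCC/C(C)=C/CC/C(C)=C/CC[C@]1(CO)[C@@H](CCCO[Si](C)(C)C(C)(C)C)C(=O)CC[C@@]1(C)O | intermediate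
22 | di-tert-butylsilylene acetal of 21 | CC(C)=CCC/C(C)=C/CC/C(C)=C/CC[C@]1(CO2)[C@@H](CCCO[Si](C)(C)C(C)(C)C)C(=O)CC[C@@]1(C)O[Si]2(C(C)(C)C)C(C)(C)C | intermediate
23 | C3 dibromomethylidene compound | CC(C)=CCC/C(C)=C/CC/C(C)=C/CC[C@]1(CO2)[C@@H](CCCO[Si](C)(C)C(C)(C)C)C(=C(Br)Br)CC[C@@]1(C)O[Si]2(C(C)(C)C)C(C)(C)C | intermediate
24 | (Z)-1-bromoethylidene compound (bromine cis to C2) | CC(C)=CCC/C(C)=C/CC/C(C)=C/CC[C@]1(CO2)[C@@H](CCCO[Si](C)(C)C(C)(C)C)/C(=C(/C)Br)CC[C@@]1(C)O[Si]2(C(C)(C)C)C(C)(C)C | intermediate
25 | vinyllithium from 24 (lithium cis to C2) | CC(C)=CCC/C(C)=C/CC/C(C)=C/CC[C@]1(CO2)[C@@H](CCCO[Si](C)(C)C(C)(C)C)/C(=C(/C)[Li])CC[C@@]1(C)O[Si]2(C(C)(C)C)C(C)(C)C | intermediate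
26 | bis-silyl-protected (Z)-enal | CC(C)=CCC/C(C)=C/CC/C(C)=C/CC[C@]1(CO2)[C@@H](CCCO[Si](C)(C)C(C)(C)C)/C(=C(/C)C=O)CC[C@@]1(C)O[Si]2(C(C)(C)C)C(C)(C)C | intermediate
27 | (2Z)-2-[(2S,3R,4R)-4-hydroxy-3-(hydroxymethyl)-2-(3-hydroxypropyl)-4-methyl-3-[(3E,7E)-4,8,12-trimethyltrideca-3,7,11-trien-1-yl]cyclohexylidene]propanal | CC(C)=CCC/C(C)=C/CC/C(C)=C/CC[C@]1(CO)[C@@H](CCCO)/C(=C(/C)C=O)CC[C@@]1(C)O | target

**Count and risks**

Total step count: 19. Longest linear sequence: 13 steps (steps 1–3, 6 and 11–19).

Steps most likely to fail: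

1. Step 6. The ester on the diene lowers its nucleophilicity, so the cycloaddition may be outrun by polymerisation of the dienophile, or the regio and exo preference may erode. The soft enolisation of step 5 may also drift toward the linear dienol ether. The fallback takes the ester out of the diene and sets out from 6. Wittig olefination with 1-(triphenylphosphoranylidene)propan-2-one should give (3E)-7-[(tert-butyldimethylsilyl)oxy]hept-3-en-2-one F1. Et3SiOTf and Et3N should give the ester-free triethyl{[(3E)-7-[(tert-butyldimethylsilyl)oxy]hepta-1,3-dien-2-yl]oxy}silane F2. Its cycloaddition with 5 (toluene, 80 °C, same topology) should give the spiro triethylsilyl enol ether F3, regiodefined toward C1. N-bromosuccinimide should convert it into the C1 α-bromo ketone F4, and Pd-catalysed methoxycarbonylation (PdCl2(PPh3)2, CO, MeOH, n-Bu3N) should return β-keto ester 11.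

2. Step 17. Oxidative addition may fail to discriminate between the two C–Br bonds, or a second methylation may follow. The fallback sets out from 22. Addition of isopropenylmagnesium bromide (THF, −78 °C) should give the C3 tertiary allylic alcohol F5. Babler–Dauben oxidative 1,3-transposition with pyridinium chlorochromate, (C5H5NH)[CrO3Cl], in CH2Cl2 should give the enal, the geometrical isomers being separated by chromatography, and the route is rejoined at 26.

3. Step 12. Magnesium chelation between ketone and ester may deliver the methyl group from the wrong face, or the nucleophile may attack the lactone carbonyl. The fallback sets out from 18. Wittig methylenation (Ph3PCH3Br, KOtBu) should give the C6 methylidene compound F6. LiAlH4 should give the C6-methylidene triol F7. Hydroxyl-directed epoxidation (VO(acac)2, t-BuOOH) guided by the homoallylic C1–CH2OH should give the spiro-epoxide F8 with oxygen cis to the hydroxymethyl group. Hydride opening at the epoxide CH2 with LiAlH4 should return tetraol 20.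

**Further compounds**

F1 | step 6 | (3E)-7-[(tert-butyldimethylsilyl)oxy]hept-3-en-2-one | CC(=O)/C=C/CCCO[Si](C)(C)C(C)(C)C
F2 | step 6 | triethyl{[(3E)-7-[(tert-butyldimethylsilyl)oxy]hepta-1,3-dien-2-yl]oxy}silane | C=C(O[Si](CC)(CC)CC)/C=C/CCCO[Si](C)(C)C(C)(C)C
F3 | step 6 | spiro triethylsilyl enol ether lacking the ester | CC[Si](CC)(CC)OC1=C[C@@H](CCCO[Si](C)(C)C(C)(C)C)[C@@]2(O[C@@H](C(C)(C)C)OC2=O)CC1
F4 | step 6 | C1 α-bromo ketone | O=C1CC[C@]2(O[C@@H](C(C)(C)C)OC2=O)[C@H](CCCO[Si](C)(C)C(C)(C)C)C1Br
F5 | step 17 | C3 tertiary allylic alcohol (isopropenyl carbinol of 22) | CC(C)=CCC/C(C)=C/CC/C(C)=C/CC[C@]1(CO2)[C@@H](CCCO[Si](C)(C)C(C)(C)C)C(O)(C(C)=C)CC[C@@]1(C)O[Si]2(C(C)(C)C)C(C)(C)C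
F6 | step 12 | C6 methylidene analogue of 18 | CC(C)=CCC/C(C)=C/CC/C(C)=C/CC[C@]1(C(=O)OC)[C@@H](CCCO[Si](C)(C)C(C)(C)C)[C@@]2(O[C@@H](C(C)(C)C)OC2=O)CCC1=C
F7 | step 12 | C6-methylidene triol | CC(C)=CCC/C(C)=C/CC/C(C)=C/CC[C@]1(CO)[C@@H](CCCO[Si](C)(C)C(C)(C)C)[C@@](CO)(O)CCC1=C
F8 | step 12 | C6 spiro-epoxide (oxygen cis to C1–CH2OH) | CC(C)=CCC/C(C)=C/CC/C(C)=C/CC[C@]1(CO)[C@@H](CCCO[Si](C)(C)C(C)(C)C)[C@@](CO)(O)CC[C@@]1(C2)O2
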